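**Retrosynthetic overview**
- The target comes from a double alcohol oxidation (C2–OH and C8–OH) of an epoxy diol; the C8–OH comes from allylic hydroxylation next to the exo-methylene.
- The oxirane (second ring, formed last) comes from hydroxyl-directed epoxidation of the Δ3 olefin of a 2β-allylic alcohol, itself made by Luche reduction of the enone.
- The 1-oxy-2-oxo-Δ3 ring pattern and the (9E)-11-hydroxy tail both come from one double Schenck ene reaction (singlet oxygen) on a trienol.
- The cyclohexene (first ring) comes from a catalytic asymmetric carbonyl-ene 1,6-cyclisation of (2Z,6Z)-farnesal, the oxo-variant of bisabolyl cation formation; it sets C1–O, C6 and the exo-methylene in one step.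
- All 15 skeletal carbons come from farnesol; only the tigloyl group is added.

Assumption: isomerically pure (2Z,6Z)-farnesol is bought as a catalogue terpene; bisabolane numbering is used (C1 = CH–O-tigloyl, C2 = C=O, C3–C4 = epoxide, C6 = ring CH carrying C7(=C14H2)–C8–C9=C10–C11).

**Route**

Step 1
Reactants: 1 (2Z,6Z)-farnesol
Product: 2 (2Z,6Z)-farnesal
Conditions: TEMPO (10 mol %), PhI(OAc)2 (1.1 equiv), CH2Cl2, 0 °C → rt
Reagents that add atoms: none
Why: Oxoammonium (TEMPO/PhI(OAc)2) oxidation of a primary allylic alcohol stops at the enal and, being non-basic, leaves the 2Z geometry intact.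

Step 2
Reactants: 2 (2Z,6Z)-farnesal
Product: 3 (1R,6S)-3-methyl-6-(6-methylhepta-1,5-dien-2-yl)cyclohex-2-en-1-ol
Conditions: confined chiral imino-imidodiphosphate Brønsted acid (2–5 mol %, enantiomer giving the 1R,6S series), CHCl3, –20 °C
Reagents that add atoms: none
Why: Proposed new method: the confined acid activates the aldehyde and the 6,7-olefin attacks C1 through a chair-like transition state with C1–O and the C6 substituent pseudo-equatorial (trans-1,6 pair, face chosen by the catalyst pocket), while the proton is taken from the C7 substituent syn to H-6, which in the 6Z isomer is the methyl group, so the exo-methylene results; the closest known reaction type is the Brønsted-acid-catalysed asymmetric intramolecular carbonyl-ene (Prins-type) cyclisation of neral to trans-isopiperitenol and of citronellal to isopulegol.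

Step 3
Reactants: 3 (1R,6S)-3-methyl-6-(6-methylhepta-1,5-dien-2-yl)cyclohex-2-en-1-ol
Product: 5 (1S,2R,6S)-6-[(4E)-6-hydroxy-6-methylhepta-1,4-dien-2-yl]-3-methylcyclohex-3-ene-1,2-diol, via bis-hydroperoxide 4 (not isolated)
Conditions: O2, hν (white LED), tetraphenylporphyrin (0.5 mol %), CH2Cl2, –20 °C; then PPh3 (2.2 equiv), –20 °C → rt
Reagents that add atoms: oxygen (as singlet oxygen), O=O
Why: Double Schenck ene reaction in which 1O2 touches only the two trisubstituted olefins: the allylic OH steers oxygen to C2 with loss of the cis pseudo-axial H-4 (Δ3 olefin, C2–O cis to C1–OH, a centre erased in step 4), the prenyl end gives the (9E)-11-hydroperoxide (about 1:1 with the separable 10-hydroperoxy isomer), and PPh3 reduces both O–O bonds.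

Step 4
Reactants: 5 (1S,2R,6S)-6-[(4E)-6-hydroxy-6-methylhepta-1,4-dien-2-yl]-3-methylcyclohex-3-ene-1,2-diol
Product: 6 (5S,6S)-6-hydroxy-5-[(4E)-6-hydroxy-6-methylhepta-1,4-dien-2-yl]-2-methylcyclohex-2-en-1-one
Conditions: activated MnO2 (15 equiv), CH2Cl2, rt
Reagents that add atoms: none
Why: MnO2 oxidises only the allylic secondary alcohol (C2) to the conjugated enone and leaves the non-allylic C1–OH and the tertiary alcohol alone.

Step 5
Reactants: 6 (5S,6S)-6-hydroxy-5-[(4E)-6-hydroxy-6-methylhepta-1,4-dien-2-yl]-2-methylcyclohex-2-en-1-one; 7 tigloyl chloride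
Product: 8 (1S,6S)-6-[(4E)-6-hydroxy-6-methylhepta-1,4-dien-2-yl]-3-methyl-2-oxocyclohex-3-en-1-yl (2E)-2-methylbut-2-enoate
Conditions: 7 (1.2 equiv), pyridine (3 equiv), DMAP (5 mol %), CH2Cl2, –20 → 0 °C
Reagents that add atoms: tigloyl chloride 7, C/C=C(\C)C(Cl)=O
Why: DMAP-catalysed acylation esterifies the secondary α-ketol OH while the tertiary allylic alcohol stays free; the equatorial C1 configuration (trans to the side chain) is also the thermodynamic one, so no stereocentre is at risk.

Step 6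
Reactants: 8 (1S,6S)-6-[(4E)-6-hydroxy-6-methylhepta-1,4-dien-2-yl]-3-methyl-2-oxocyclohex-3-en-1-yl (2E)-2-methylbut-2-enoate
Product: 9 (1S,2S,6S)-2-hydroxy-6-[(4E)-6-hydroxy-6-methylhepta-1,4-dien-2-yl]-3-methylcyclohex-3-en-1-yl (2E)-2-methylbut-2-enoate
Conditions: NaBH4 (1.0 equiv), CeCl3·7H2O (1.1 equiv), MeOH, –78 °C
Reagents that add atoms: none
Why: Luche 1,2-reduction with axial hydride delivery anti to the C6 side chain (as in carvone → cis-carveol) gives the equatorial 2β-alcohol, cis to the side chain and trans to the ester, without touching the tiglate.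

Step 7
Reactants: 9 (1S,2S,6S)-2-hydroxy-6-[(4E)-6-hydroxy-6-methylhepta-1,4-dien-2-yl]-3-methylcyclohex-3-en-1-yl (2E)-2-methylbut-2-enoate
Product: 10 (1S,2R,3R,4S,6S)-3,4-epoxy-2-hydroxy-6-[(4E)-6-hydroxy-6-methylhepta-1,4-dien-2-yl]-3-methylcyclohexyl (2E)-2-methylbut-2-enoate
Conditions: VO(acac)2 (5 mol %), t-BuOOH (1.2 equiv), CH2Cl2, 0 °C
Reagents that add atoms: tert-butyl hydroperoxide, CC(C)(C)OO
Why: Hydroxyl-directed vanadium-catalysed epoxidation delivers oxygen syn to the secondary allylic OH, setting C3 and C4 with the oxirane cis to the side chain; the exo-methylene and tiglate have no directing OH, and the tertiary allylic alcohol on a 1,2-disubstituted olefin reacts much more slowly.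

Step 8
Reactants: 10 (1S,2R,3R,4S,6S)-3,4-epoxy-2-hydroxy-6-[(4E)-6-hydroxy-6-methylhepta-1,4-dien-2-yl]-3-methylcyclohexyl (2E)-2-methylbut-2-enoate
Product: 11 (1S,2R,3R,4S,6S)-6-[(4E)-3,6-dihydroxy-6-methylhepta-1,4-dien-2-yl]-3,4-epoxy-2-hydroxy-3-methylcyclohexyl (2E)-2-methylbut-2-enoate
Conditions: SeO2 (0.3 equiv, catalytic), t-BuOOH (2 equiv), CH2Cl2, 0 °C → rt
Reagents that add atoms: selenium dioxide, O=[Se]=O (transfers the oxygen); tert-butyl hydroperoxide, CC(C)(C)OO (terminal oxidant, re-oxidises selenium)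
Why: SeO2 allylic hydroxylation (ene reaction then [2,3]-sigmatropic shift) oxidises the allylic CH2 of a 1,1-disubstituted olefin with retention of the exo-methylene, and C8 is the only such CH2 (it is also allylic to Δ9); the new carbinol centre is an inconsequential epimer mixture.

Step 9
Reactants: 11 (1S,2R,3R,4S,6S)-6-[(4E)-3,6-dihydroxy-6-methylhepta-1,4-dien-2-yl]-3,4-epoxy-2-hydroxy-3-methylcyclohexyl (2E)-2-methylbut-2-enoate
Product: 12 (1S,3S,4S,6S)-3,4-epoxy-6-[(4E)-6-hydroxy-6-methyl-3-oxohepta-1,4-dien-2-yl]-3-methyl-2-oxocyclohexyl (2E)-2-methylbut-2-enoate (CNP0263368.1)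
Conditions: Dess–Martin periodinane (2.6 equiv), CH2Cl2, 0 °C → rt
Reagents that add atoms: none
Why: Dess–Martin oxidation converts both secondary alcohols (epoxy alcohol → epoxy ketone, bis-allylic alcohol → cross-conjugated dienone) under non-basic conditions that leave the tertiary alcohol, oxirane, ester and the C1 centre untouched.

**Compound list**

1 | (2Z,6Z)-farnesol, (2Z,6Z)-3,7,11-trimethyldodeca-2,6,10-trien-1-ol | OC/C=C(C)\CC/C=C(C)\CCC=C(C)C | starting material
2 | (2Z,6Z)-farnesal | O=C/C=C(C)\CC/C=C(C)\CCC=C(C)C | intermediate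
3 | (1R,6S)-3-methyl-6-(6-methylhepta-1,5-dien-2-yl)cyclohex-2-en-1-ol (OH trans to side chain) | C=C(CCC=C(C)C)[C@@H]1CCC(C)=C[C@H]1O | intermediate
4 | (1S,2R,6S)-2-hydroperoxy-6-[(4E)-6-hydroperoxy-6-methylhepta-1,4-dien-2-yl]-3-methylcyclohex-3-en-1-ol (bis-hydroperoxide) | C=C(C/C=C/C(C)(C)OO)[C@@H]1CC=C(C)[C@@H](OO)[C@H]1O | intermediate
5 | (1S,2R,6S)-6-[(4E)-6-hydroxy-6-methylhepta-1,4-dien-2-yl]-3-methylcyclohex-3-ene-1,2-diol | C=C(C/C=C/C(C)(C)O)[C@@H]1CC=C(C)[C@@H](O)[C@H]1O | intermediate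
6 | (5S,6S)-6-hydroxy-5-[(4E)-6-hydroxy-6-methylhepta-1,4-dien-2-yl]-2-methylcyclohex-2-en-1-one | C=C(C/C=C/C(C)(C)O)[C@@H]1CC=C(C)C(=O)[C@H]1O | intermediate
7 | tigloyl chloride, (2E)-2-methylbut-2-enoyl chloride | C/C=C(\C)C(Cl)=O | starting material
8 | (1S,6S)-6-[(4E)-6-hydroxy-6-methylhepta-1,4-dien-2-yl]-3-methyl-2-oxocyclohex-3-en-1-yl (2E)-2-methylbut-2-enoate | C=C(C/C=C/C(C)(C)O)[C@@H]1CC=C(C)C(=O)[C@H]1OC(=O)/C(C)=C/C | intermediate
9 | (1S,2S,6S)-2-hydroxy-6-[(4E)-6-hydroxy-6-methylhepta-1,4-dien-2-yl]-3-methylcyclohex-3-en-1-yl (2E)-2-methylbut-2-enoate (2-OH cis to side chain, trans to ester) | C=C(C/C=C/C(C)(C)O)[C@@H]1CC=C(C)[C@H](O)[C@H]1OC(=O)/C(C)=C/C | intermediate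
10 | (1S,2R,3R,4S,6S)-3,4-epoxy-2-hydroxy-6-[(4E)-6-hydroxy-6-methylhepta-1,4-dien-2-yl]-3-methylcyclohexyl (2E)-2-methylbut-2-enoate (oxirane and 2-OH cis to side chain) | C=C(C/C=C/C(C)(C)O)[C@@H]1C[C@@H]2O[C@]2(C)[C@H](O)[C@H]1OC(=O)/C(C)=C/C | intermediate
11 | (1S,2R,3R,4S,6S)-6-[(4E)-3,6-dihydroxy-6-methylhepta-1,4-dien-2-yl]-3,4-epoxy-2-hydroxy-3-methylcyclohexyl (2E)-2-methylbut-2-enoate (both epimers at the new side-chain carbinol) | C=C(C(O)/C=C/C(C)(C)O)[C@@H]1C[C@@H]2O[C@]2(C)[C@H](O)[C@H]1OC(=O)/C(C)=C/C | intermediate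
12 | (1S,3S,4S,6S)-3,4-epoxy-6-[(4E)-6-hydroxy-6-methyl-3-oxohepta-1,4-dien-2-yl]-3-methyl-2-oxocyclohexyl (2E)-2-methylbut-2-enoate | C=C(C(=O)/C=C/C(C)(C)O)[C@@H]1C[C@@H]2O[C@]2(C)C(=O)[C@H]1OC(=O)/C(C)=C/C | target

**Step count and risk**

Total steps: 9. Longest linear sequence: 9 (1 → 12); tigloyl chloride 7 is bought.

Steps most likely to fail:

Step 2. The cyclisation is untested on the C15 enal; enantio- and trans-selectivity, proton loss toward the methyl group, and acid-lability of the allylic alcohol 3 are all open. The fallback sets out from 2 and returns at 3. Compound 2 is cyclised with Me2AlCl (1.1 equiv, CH2Cl2, –78 °C), a Lewis-acid type-I carbonyl-ene reaction in which the aluminium alkoxide takes the hydrogen from the alkyl group syn to H-6, to give the racemic trans-alcohol F1. F1 is then resolved with Candida antarctica lipase B and vinyl acetate, which by Kazlauskas' rule should acylate the (1R)-enantiomer to the (1R,6S)-acetate F2. F2 is separated from the unreacted (1S,6R)-alcohol and methanolysed (K2CO3, MeOH) to 3.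

Step 3. Ring hydrogen abstraction may go to the methyl group instead of C4 (giving the useless exocyclic isomer), and the tail gives only about half of the wanted tertiary hydroperoxide. The fallback sets out from 3 and returns at 8, building the ring enone without singlet oxygen. VO(acac)2/t-BuOOH epoxidises only the allylic-alcohol olefin, syn to OH, to give the epoxy alcohol F3. Tigloyl chloride 7 with pyridine then gives the epoxy tiglate F4. Pyridinium chloride opens the oxirane trans-diaxially at the tertiary carbon to the chlorohydrin F5, and Dess–Martin oxidation gives the α-chloro ketone F6. Li2CO3/LiBr in DMF removes HCl anti-periplanar toward C4 to give the conjugated enone F7, which still carries the prenyl tail. A Schenck ene reaction that now touches only the prenyl olefin gives the tail hydroperoxide F8, and PPh3 reduces it to 8.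

Step 8. Selenium dioxide on the polyfunctional 10 may over-oxidise or give a low yield. The fallback sets out from 10 and returns at 11, replacing direct C–H oxidation by an olefin functionalisation and transposition. Ene-type chlorination (NCS, 10 mol % PhSeCl, CH2Cl2) of the 1,1-disubstituted olefin gives the rearranged allylic chloride F9 (14-chloro-7,9-diene). PhSNa (THF, 0 °C) displaces the primary allylic chloride faster than it opens the oxirane, giving the allylic sulfide F10. mCPBA (1 equiv, –78 °C) gives the sulfoxide F11, whose Mislow–Evans [2,3] shift in the presence of Et2NH puts oxygen on C8 and restores the exo-methylene, giving 11.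

Further compounds
F1 | step 2 | racemic trans-alcohol, rac-trans-3-methyl-6-(6-methylhepta-1,5-dien-2-yl)cyclohex-2-en-1-ol (both enantiomers, drawn without wedges) | C=C(CCC=C(C)C)C1CCC(C)=CC1O
F2 | step 2 | (1R,6S)-acetate, (1R,6S)-3-methyl-6-(6-methylhepta-1,5-dien-2-yl)cyclohex-2-en-1-yl acetate | C=C(CCC=C(C)C)[C@@H]1CCC(C)=C[C@H]1OC(C)=O
F3 | step 3 | epoxy alcohol, 2,3-epoxide of 3 with the oxirane cis to the 1-OH and trans to the side chain | C=C(CCC=C(C)C)[C@@H]1CC[C@@]2(C)O[C@H]2[C@H]1O
F4 | step 3 | epoxy tiglate, (2E)-2-methylbut-2-enoate of F3 | C=C(CCC=C(C)C)[C@@H]1CC[C@@]2(C)O[C@H]2[C@H]1OC(=O)/C(C)=C/C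
F5 | step 3 | chlorohydrin, 3-chloro-2-hydroxy-3-methyl-6-(6-methylhepta-1,5-dien-2-yl)cyclohexyl tiglate (Cl cis to side chain, 2-OH cis to ester) | C=C(CCC=C(C)C)[C@@H]1CC[C@](C)(Cl)[C@@H](O)[C@H]1OC(=O)/C(C)=C/C
F6 | step 3 | α-chloro ketone, 3-chloro-3-methyl-6-(6-methylhepta-1,5-dien-2-yl)-2-oxocyclohexyl tiglate | C=C(CCC=C(C)C)[C@@H]1CC[C@](C)(Cl)C(=O)[C@H]1OC(=O)/C(C)=C/C
F7 | step 3 | enone, (1S,6S)-3-methyl-6-(6-methylhepta-1,5-dien-2-yl)-2-oxocyclohex-3-en-1-yl tiglate | C=C(CCC=C(C)C)[C@@H]1CC=C(C)C(=O)[C@H]1OC(=O)/C(C)=C/C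
F8 | step 3 | tail hydroperoxide, 11-hydroperoxide corresponding to 8 | C=C(C/C=C/C(C)(C)OO)[C@@H]1CC=C(C)C(=O)[C@H]1OC(=O)/C(C)=C/C
F9 | step 8 | allylic chloride, 14-chloro-7,9-diene derived from 10 (7,8-olefin E/Z mixture) | ClCC(=C/C=C/C(C)(C)O)[C@@H]1C[C@@H]2O[C@]2(C)[C@H](O)[C@H]1OC(=O)/C(C)=C/C
F10 | step 8 | allylic sulfide, 14-phenylthio-7,9-diene | c1ccccc1SCC(=C/C=C/C(C)(C)O)[C@@H]2C[C@@H]3O[C@]3(C)[C@H](O)[C@H]2OC(=O)/C(C)=C/C
F11 | step 8 | sulfoxide, 14-phenylsulfinyl-7,9-diene (sulfur epimers) | O=S(c1ccccc1)CC(=C/C=C/C(C)(C)O)[C@@H]2C[C@@H]3O[C@]3(C)[C@H](O)[C@H]2OC(=O)/C(C)=C/C
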